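The ten ring carbons come from 6-methoxy-1-tetralone, and the route rests on disconnecting the angular C14 methyl from the quaternary ring-fusion carbon C10. A single carbinol at C4 (ring A), set by catalytic ketone reduction, steers a zinc carbenoid onto the β face of the tetrasubstituted C5=C10 alkene shared by rings A and B. One operation thus forms C10–C14, a temporary C5–C14 bond and the C10 configuration. The precursor is the (S)-allylic alcohol 5, an octal-5(10)-en-4β-ol carrying C8 as a dioxolane. Reductive opening of the derived cyclopropyl ketone, a diosphenol route to the 4-methyl-4-en-3-one, C7/C8 elaboration and a final singlet-oxygen ene reaction complete the target.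

Key step: step 4

Remark on the chemistry: eudesmane numbering (C1–C15) is used for all bicyclic intermediates. Ketone 11 is drawn as its trans-fused C5 epimer and acyloin 14 without configuration at C3, because both centres become sp2 in step 8.

Step 1
Reactants: 1 6-methoxy-1-tetralone
Product: 2 (S)-6-methoxy-1,2,3,4-tetrahydronaphthalen-1-ol
Conditions: RuCl(p-cymene)[(S,S)-TsDPEN] (1 mol %), HCO2H–Et3N (5:2), 40 °C
Reagents that add atoms: none
Why: Noyori–Ikariya asymmetric transfer hydrogenation of an aryl alkyl ketone, in which the (S,S)-diamine ligand should deliver hydride to the face that gives the (S)-carbinol, the future 4β-hydroxyl.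

Step 2
Reactants: 2 (S)-6-methoxy-1,2,3,4-tetrahydronaphthalen-1-ol
Product: 3 (S)-6-methoxy-1,2,3,4,5,8-hexahydronaphthalen-1-ol
Conditions: Li, NH3(l), THF, t-BuOH, −78 → −33 °C; then NH4Cl
Reagents that add atoms: none
Why: Birch reduction, in which the methoxy group fixes the 2,5-dihydro pattern (enol ether C7=C8 and tetrasubstituted C5=C10 alkene) while the benzylic oxygen, carried as its lithium alkoxide, should resist C–O hydrogenolysis and the carbinol centre is untouched.

Step 3
Reactants: 3 (S)-6-methoxy-1,2,3,4,5,8-hexahydronaphthalen-1-ol; 4 ethylene glycol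
Product: 5 (S)-8,8-ethylenedioxy-octal-5(10)-en-4β-ol
Conditions: ethylene glycol (5 equiv), PPTS (cat.), CH2Cl2, 0 °C → rt; Et3N quench
Reagents that add atoms: ethylene glycol, OCCO
Why: acid-catalysed enol ether–diol exchange (transketalisation), in which protonation at C7 gives a C8 oxocarbenium ion that the diol captures with loss of methanol, so the ketone is never free and the C5=C10 alkene cannot move into conjugation.

Step 4
Reactants: 5 (S)-8,8-ethylenedioxy-octal-5(10)-en-4β-ol; 6 diiodomethane
Product: 8 8,8-ethylenedioxy-5β,10β-methanodecalin-4β-ol, via ethylzinc C4-alkoxide 7 (not isolated)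
Conditions: Et2Zn (5 equiv), CH2I2 (10 equiv), CH2Cl2, 0 °C → rt; aq. NH4Cl
Reagents that add atoms: diiodomethane, ICI
Why: Hydroxyl-directed Simmons–Smith cyclopropanation under Furukawa conditions, the closest known reaction being the syn-cyclopropanation of cyclic allylic alcohols: Et2Zn turns the C4 hydroxyl into a zinc alkoxide and, with CH2I2, forms the carbenoid EtZnCH2I, which that alkoxide holds. Methylene is then transferred to C5=C10 through a concerted butterfly transition state, so the ring C5–C10–C14 closes by one suprafacial [2+1] addition that forms C10–C14 and the temporary C5–C14 bond together. Both new stereocentres (C5 and C10) are controlled by the C4 carbinol, because the bound carbenoid can only reach the alkene face that carries the oxygen, which places C14 on the β face, cis to the C4 oxygen. The step needs β-face selectivity and chemoselectivity: the first comes from the pseudo-axial zinc alkoxide, the second from the fact that the electron-rich tetrasubstituted alkene is the only alkene present and the dioxolane is inert to the carbenoid.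

Step 5
Reactants: 8 8,8-ethylenedioxy-5β,10β-methanodecalin-4β-ol
Product: 9 8,8-ethylenedioxy-5β,10β-methanodecalin-4-one
Conditions: Dess–Martin periodinane, NaHCO3, CH2Cl2, 0 °C → rt
Reagents that add atoms: none
Why: Dess–Martin oxidation of a secondary carbinol under buffered conditions that spare the cyclopropylcarbinyl system and the ketal, erasing the carbinol centre after it has done its work.

Step 6
Reactants: 9 8,8-ethylenedioxy-5β,10β-methanodecalin-4-one
Product: 11 8,8-ethylenedioxy-10β-methyl-5α-decalin-4-one, via lithium C4–C5 enolate 10 (not isolated)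
Conditions: Li (2.2 equiv), NH3(l), THF, −78 °C; then solid NH4Cl
Reagents that add atoms: none
Why: dissolving-metal reductive opening of a conjugated cyclopropyl ketone, in which the ketyl cleaves the C5–C14 bond (the cyclopropane bond best aligned with the carbonyl π system), leaving C14 as the β-methyl on C10 and an enolate that should protonate on the α face to give the trans ring fusion.

Step 7
Reactants: 11 8,8-ethylenedioxy-10β-methyl-5α-decalin-4-one; 12 2-(phenylsulfonyl)-3-phenyloxaziridine
Product: 14 8,8-ethylenedioxy-3-hydroxy-10β-methyl-5α-decalin-4-one, via potassium C3–C4 enolate 13 (not isolated)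
Conditions: KN(SiMe3)2 (1.1 equiv), THF, −78 °C; then 12, −78 °C; aq. NH4Cl
Reagents that add atoms: 2-(phenylsulfonyl)-3-phenyloxaziridine, O=S(=O)(N1OC1c1ccccc1)c1ccccc1
Why: kinetic deprotonation should remove a C3 methylene proton in preference to the hindered tertiary C5–H, and the enolate is hydroxylated by the N-sulfonyloxaziridine (Davis enolate oxidation), the C3 configuration being irrelevant.

Step 8
Reactants: 14 8,8-ethylenedioxy-3-hydroxy-10β-methyl-5α-decalin-4-one
Product: 16 8,8-ethylenedioxy-4-hydroxy-10β-methyl-octal-4-en-3-one, via 3,4-dione 15 (not isolated)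
Conditions: Dess–Martin periodinane, NaHCO3, CH2Cl2, rt; then DBU (0.2 equiv), rt
Reagents that add atoms: none
Why: Dess–Martin oxidation of the acyloin to the 1,2-dione followed by base-mediated tautomerisation, which should settle on the conjugated, hydrogen-bonded diosphenol with the tetrasubstituted C4=C5 enol and so erases C3 and C5.

Step 9
Reactants: 16 8,8-ethylenedioxy-4-hydroxy-10β-methyl-octal-4-en-3-one; 17 trifluoromethanesulfonic anhydride
Product: 18 8,8-ethylenedioxy-10β-methyl-3-oxo-octal-4-en-4-yl trifluoromethanesulfonate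
Conditions: Tf2O (1.2 equiv), pyridine, CH2Cl2, −78 → 0 °C
Reagents that add atoms: trifluoromethanesulfonic anhydride, FC(F)(F)S(=O)(=O)OS(=O)(=O)C(F)(F)F
Why: O-sulfonylation of the enol hydroxyl of a diosphenol to an α-triflyloxy enone, which locks the double bond at C4=C5 and activates C4 for cross-coupling.

Step 10
Reactants: 18 8,8-ethylenedioxy-10β-methyl-3-oxo-octal-4-en-4-yl trifluoromethanesulfonate; 19 tetramethylstannane
Product: 20 8,8-ethylenedioxy-4,10β-dimethyl-octal-4-en-3-one
Conditions: SnMe4 (3 equiv), Pd(PPh3)4 (5 mol %), LiCl (3 equiv), CuI (10 mol %), DMF, 80 °C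
Reagents that add atoms: tetramethylstannane, C[Sn](C)(C)C
Why: Stille coupling, in which zerovalent palladium inserts into the electron-poor alkenyl C–OTf bond, methyl is transferred from tin and reductive elimination places C15 on C4 without moving the C4=C5 double bond.

Step 11
Reactants: 20 8,8-ethylenedioxy-4,10β-dimethyl-octal-4-en-3-one
Product: 21 8,8-ethylenedioxy-4,10β-dimethyl-octal-4-en-3β-ol
Conditions: NaBH4, CeCl3·7H2O, MeOH, −20 °C
Reagents that add atoms: none
Why: Luche 1,2-reduction, in which hydride should add axially from the α face, away from the β-methyl on C10, to give the equatorial 3β-allylic alcohol.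

Step 12
Reactants: 21 8,8-ethylenedioxy-4,10β-dimethyl-octal-4-en-3β-ol; 22 isobutyryl chloride
Product: 23 8,8-ethylenedioxy-4,10β-dimethyl-octal-4-en-3β-yl isobutyrate
Conditions: i-PrCOCl (1.5 equiv), pyridine, DMAP (cat.), CH2Cl2, 0 °C → rt
Reagents that add atoms: isobutyryl chloride, CC(C)C(=O)Cl
Why: DMAP-catalysed acylation (nucleophilic acyl substitution) of the equatorial allylic alcohol installs the C3 isobutyrate with retention at C3.

Step 13
Reactants: 23 8,8-ethylenedioxy-4,10β-dimethyl-octal-4-en-3β-yl isobutyrate; 24 water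
Product: 25 4,10β-dimethyl-8-oxo-octal-4-en-3β-yl isobutyrate
Conditions: PPTS (0.2 equiv), acetone–H2O (10:1), 50 °C
Reagents that add atoms: water, O
Why: mild acid-catalysed ketal hydrolysis frees the C8 ketone under conditions too weak to ionise the allylic ester, and the C4=C5 alkene has no path into conjugation with C8 because C10 is quaternary.

Step 14
Reactants: 25 4,10β-dimethyl-8-oxo-octal-4-en-3β-yl isobutyrate; 26 allyl bromide
Product: 29 7β-allyl-4,10β-dimethyl-8-oxo-octal-4-en-3β-yl isobutyrate, via lithium C7–C8 enolate 27 (not isolated), via 7α-allyl epimer 28 (not isolated)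
Conditions: LiN(i-Pr)2 (1.05 equiv), THF, −78 °C; allyl bromide (1.5 equiv), DMPU, −78 → −20 °C; work-up; then DBU, toluene, 40 °C
Reagents that add atoms: allyl bromide, C=CCBr
Why: kinetic enolate alkylation (SN2), in which deprotonation should occur at C7 and not at C9 next to quaternary C10 or at the less acidic ester α-CH, axial attack should give mainly the 7α-allyl ketone, and DBU equilibration through the enol then places the allyl group equatorial (7β).

Step 15
Reactants: 29 7β-allyl-4,10β-dimethyl-8-oxo-octal-4-en-3β-yl isobutyrate; 30 acetic anhydride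
Product: 32 8β-acetoxy-7β-allyl-4,10β-dimethyl-octal-4-en-3β-yl isobutyrate, via lithium 8β-alkoxide 31 (not isolated)
Conditions: LiBH(s-Bu)3 (1.1 equiv), THF, −78 °C; then Ac2O (3 equiv), DMAP (0.2 equiv), −78 °C → rt; aq. NaHCO3
Reagents that add atoms: acetic anhydride, CC(=O)OC(C)=O
Why: ketone reduction by a bulky trialkylborohydride with in situ O-acylation, in which hydride should attack C8 equatorially from the α face because axial approach is blocked by the syn-axial C10 methyl, giving the axial 8β-alkoxide cis to the 7β-allyl group, trapped as its acetate.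

Step 16
Reactants: 32 8β-acetoxy-7β-allyl-4,10β-dimethyl-octal-4-en-3β-yl isobutyrate; 33 sodium periodate
Product: 35 8β-acetoxy-4,10β-dimethyl-7β-(2-oxoethyl)-octal-4-en-3β-yl isobutyrate, via terminal 1,2-diol 34 (not isolated)
Conditions: OsO4 (2 mol %), NaIO4 (4 equiv), 2,6-lutidine, dioxane–H2O (3:1), rt
Reagents that add atoms: sodium periodate, [Na+].[O-]I(=O)(=O)=O (oxygen relayed through OsO4, O=[Os](=O)(=O)=O)
Why: Lemieux–Johnson oxidation (catalytic dihydroxylation, then periodate glycol cleavage) should act only on the monosubstituted terminal alkene, because OsO4 adds very slowly to the hindered tetrasubstituted C4=C5 alkene, and gives the C12 aldehyde.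

Step 17
Reactants: 35 8β-acetoxy-4,10β-dimethyl-7β-(2-oxoethyl)-octal-4-en-3β-yl isobutyrate; 36 N,N-dimethylmethyleneiminium iodide
Product: 38 8β-acetoxy-3β-isobutyryloxy-eudesma-4,11(13)-dien-12-al, via Mannich base 37 (not isolated)
Conditions: Me2N=CH2 I (2 equiv), Et3N (3 equiv), CH2Cl2, rt
Reagents that add atoms: N,N-dimethylmethyleneiminium iodide, C=[N+](C)C.[I-]
Why: Mannich reaction of the aldehyde at C11 with the iminium salt followed by β-elimination of dimethylamine, the standard α-methylenation of aldehydes, builds the C11=C13 methylene under conditions mild enough to leave C7 and both esters untouched.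

Step 18
Reactants: 38 8β-acetoxy-3β-isobutyryloxy-eudesma-4,11(13)-dien-12-al; 39 sodium chlorite
Product: 40 8β-acetoxy-3β-isobutyryloxy-eudesma-4,11(13)-dien-12-oic acid
Conditions: NaClO2, NaH2PO4, 2-methylbut-2-ene (excess), t-BuOH–H2O, 0 °C → rt
Reagents that add atoms: sodium chlorite, [Na+].[O-]Cl=O
Why: Pinnick oxidation converts the enal into the acrylic acid without alkene migration, the excess scavenger intercepting HOCl before it can attack the electron-rich C4=C5 alkene.

Step 19
Reactants: 40 8β-acetoxy-3β-isobutyryloxy-eudesma-4,11(13)-dien-12-oic acid; 41 iodomethane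
Product: 42 methyl 8β-acetoxy-3β-isobutyryloxy-eudesma-4,11(13)-dien-12-oate
Conditions: MeI (3 equiv), K2CO3 (1.5 equiv), DMF, rt
Reagents that add atoms: iodomethane, CI
Why: O-alkylation (SN2) of the carboxylate, chosen over diazoalkane reagents because these can add to acrylates as 1,3-dipoles, with both secondary esters stable to carbonate in DMF.

Step 20
Reactants: 42 methyl 8β-acetoxy-3β-isobutyryloxy-eudesma-4,11(13)-dien-12-oate; 43 dioxygen
Product: 44 methyl 8β-acetoxy-5α-hydroperoxy-3β-isobutyryloxy-eudesma-4(15),11(13)-dien-12-oate (CNP0244758.1)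
Conditions: O2, visible light, tetraphenylporphyrin (cat.), CH2Cl2, −20 °C
Reagents that add atoms: dioxygen, O=O
Why: Schenck ene reaction of singlet oxygen with the only electron-rich alkene, in which attack on the α face, opposite the C10 β-methyl, should place oxygen on C5 while a C15 hydrogen is abstracted, giving the 5α-hydroperoxide and the C4=C15 methylene, the electron-poor acrylate staying inert.

Compound list
1 | 6-methoxy-1-tetralone | COc1ccc2c(c1)CCCC2=O | starting material
2 | (S)-6-methoxy-1,2,3,4-tetrahydronaphthalen-1-ol | O[C@H]1CCCc2cc(OC)ccc12 | intermediate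
3 | (S)-6-methoxy-1,2,3,4,5,8-hexahydronaphthalen-1-ol | O[C@H]1CCCC2=C1CC=C(OC)C2 | intermediate
4 | ethylene glycol | OCCO | starting material
5 | (S)-8,8-ethylenedioxy-octal-5(10)-en-4β-ol | O[C@H]1CCCC2=C1CCC3(C2)OCCO3 | intermediate
6 | diiodomethane | ICI | starting material
7 | ethylzinc C4-alkoxide of 5 | CC[Zn]O[C@H]1CCCC2=C1CCC3(C2)OCCO3 | intermediate
8 | 8,8-ethylenedioxy-5β,10β-methanodecalin-4β-ol | O[C@H]1CCC[C@@]23C[C@@]12CCC4(C3)OCCO4 | intermediate
9 | 8,8-ethylenedioxy-5β,10β-methanodecalin-4-one | O=C1CCC[C@@]23C[C@@]12CCC4(C3)OCCO4 | intermediate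
10 | lithium C4–C5 enolate of 11 | [Li+].[O-]C1=C2CCC3(OCCO3)C[C@@]2(C)CCC1 | intermediate
11 | 8,8-ethylenedioxy-10β-methyl-5α-decalin-4-one (trans-fused) | O=C1CCC[C@]2(C)CC3(OCCO3)CC[C@@H]12 | intermediate
12 | 2-(phenylsulfonyl)-3-phenyloxaziridine | O=S(=O)(N1OC1c1ccccc1)c1ccccc1 | starting material
13 | potassium C3–C4 enolate of 11 | [K+].[O-]C1=CCC[C@]2(C)CC3(OCCO3)CC[C@@H]12 | intermediate
14 | 8,8-ethylenedioxy-3-hydroxy-10β-methyl-5α-decalin-4-one (C3 epimers) | O=C1C(O)CC[C@]2(C)CC3(OCCO3)CC[C@@H]12 | intermediate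
15 | 8,8-ethylenedioxy-10β-methyl-5α-decalin-3,4-dione | O=C1C(=O)CC[C@]2(C)CC3(OCCO3)CC[C@@H]12 | intermediate
16 | 8,8-ethylenedioxy-4-hydroxy-10β-methyl-octal-4-en-3-one (diosphenol) | O=C1CC[C@]2(C)CC3(OCCO3)CCC2=C1O | intermediate
17 | trifluoromethanesulfonic anhydride | FC(F)(F)S(=O)(=O)OS(=O)(=O)C(F)(F)F | starting material
18 | 8,8-ethylenedioxy-10β-methyl-3-oxo-octal-4-en-4-yl trifluoromethanesulfonate | O=C1CC[C@]2(C)CC3(OCCO3)CCC2=C1OS(=O)(=O)C(F)(F)F | intermediate
19 | tetramethylstannane | C[Sn](C)(C)C | starting material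
20 | 8,8-ethylenedioxy-4,10β-dimethyl-octal-4-en-3-one | O=C1CC[C@]2(C)CC3(OCCO3)CCC2=C1C | intermediate
21 | 8,8-ethylenedioxy-4,10β-dimethyl-octal-4-en-3β-ol | O[C@H]1CC[C@]2(C)CC3(OCCO3)CCC2=C1C | intermediate
22 | isobutyryl chloride | CC(C)C(=O)Cl | starting material
23 | 8,8-ethylenedioxy-4,10β-dimethyl-octal-4-en-3β-yl isobutyrate | CC(C)C(=O)O[C@H]1CC[C@]2(C)CC3(OCCO3)CCC2=C1C | intermediate
24 | water | O | starting material
25 | 4,10β-dimethyl-8-oxo-octal-4-en-3β-yl isobutyrate | CC(C)C(=O)O[C@H]1CC[C@]2(C)CC(=O)CCC2=C1C | intermediate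
26 | allyl bromide | C=CCBr | starting material
27 | lithium C7–C8 enolate of 25 | [Li+].CC(C)C(=O)O[C@H]1CC[C@]2(C)CC([O-])=CCC2=C1C | intermediate
28 | 7α-allyl-4,10β-dimethyl-8-oxo-octal-4-en-3β-yl isobutyrate | CC(C)C(=O)O[C@H]1CC[C@]2(C)CC(=O)[C@H](CC=C)CC2=C1C | intermediate
29 | 7β-allyl-4,10β-dimethyl-8-oxo-octal-4-en-3β-yl isobutyrate | CC(C)C(=O)O[C@H]1CC[C@]2(C)CC(=O)[C@@H](CC=C)CC2=C1C | intermediate
30 | acetic anhydride | CC(=O)OC(C)=O | starting material
31 | lithium 8β-alkoxide from 29 | [Li+].CC(C)C(=O)O[C@H]1CC[C@]2(C)C[C@@H]([O-])[C@@H](CC=C)CC2=C1C | intermediate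
32 | 8β-acetoxy-7β-allyl-4,10β-dimethyl-octal-4-en-3β-yl isobutyrate | CC(C)C(=O)O[C@H]1CC[C@]2(C)C[C@@H](OC(C)=O)[C@@H](CC=C)CC2=C1C | intermediate
33 | sodium periodate | [Na+].[O-]I(=O)(=O)=O | starting material
34 | 8β-acetoxy-7β-(2,3-dihydroxypropyl)-4,10β-dimethyl-octal-4-en-3β-yl isobutyrate | CC(C)C(=O)O[C@H]1CC[C@]2(C)C[C@@H](OC(C)=O)[C@@H](CC(O)CO)CC2=C1C | intermediate
35 | 8β-acetoxy-4,10β-dimethyl-7β-(2-oxoethyl)-octal-4-en-3β-yl isobutyrate | CC(C)C(=O)O[C@H]1CC[C@]2(C)C[C@@H](OC(C)=O)[C@@H](CC=O)CC2=C1C | intermediate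
36 | N,N-dimethylmethyleneiminium iodide | C=[N+](C)C.[I-] | starting material
37 | 13-(dimethylamino) Mannich base of 35 | CC(C)C(=O)O[C@H]1CC[C@]2(C)C[C@@H](OC(C)=O)[C@@H](C(CN(C)C)C=O)CC2=C1C | intermediate
38 | 8β-acetoxy-3β-isobutyryloxy-eudesma-4,11(13)-dien-12-al | CC(C)C(=O)O[C@H]1CC[C@]2(C)C[C@@H](OC(C)=O)[C@@H](C(=C)C=O)CC2=C1C | intermediate
39 | sodium chlorite | [Na+].[O-]Cl=O | starting material
40 | 8β-acetoxy-3β-isobutyryloxy-eudesma-4,11(13)-dien-12-oic acid | CC(C)C(=O)O[C@H]1CC[C@]2(C)C[C@@H](OC(C)=O)[C@@H](C(=C)C(=O)O)CC2=C1C | intermediate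
41 | iodomethane | CI | starting material
42 | methyl 8β-acetoxy-3β-isobutyryloxy-eudesma-4,11(13)-dien-12-oate | CC(C)C(=O)O[C@H]1CC[C@]2(C)C[C@@H](OC(C)=O)[C@@H](C(=C)C(=O)OC)CC2=C1C | intermediate
43 | dioxygen | O=O | starting material
44 | methyl 8β-acetoxy-5α-hydroperoxy-3β-isobutyryloxy-eudesma-4(15),11(13)-dien-12-oate | C=C(C(=O)OC)[C@H]1C[C@@]2(OO)C(=C)[C@@H](OC(=O)C(C)C)CC[C@]2(C)C[C@H]1OC(C)=O | target

Total step count: 20. Longest linear sequence: 20 steps (fully linear from 1).

Steps most likely to fail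

Step 4. The carbenoid transfer may stall on the hindered tetrasubstituted alkene, or zinc Lewis acidity may ionise the allylic carbinol or open the dioxolane. The fallback delivers the methylene under steric control and sets out from 1. Transfer hydrogenation with the enantiomeric catalyst RuCl(p-cymene)[(R,R)-TsDPEN] gives (R)-6-methoxy-1,2,3,4-tetrahydronaphthalen-1-ol F1. Birch reduction then gives (R)-6-methoxy-1,2,3,4,5,8-hexahydronaphthalen-1-ol F2, and glycol exchange gives (R)-8,8-ethylenedioxy-octal-5(10)-en-4α-ol F3. Silylation (TBSCl, imidazole, DMF) gives the 4α-silyl ether F4, whose pseudo-axial silyloxy group shields the α face. Dibromocarbene (CHBr3, KOt-Bu, pentane, 0 °C) should therefore add to the β face to give the 14,14-dibromo-5β,10β-methanodecalin F5. Radical debromination (Bu3SnH, AIBN, toluene, 80 °C) gives the cyclopropane silyl ether F6, and Bu4NF frees 8,8-ethylenedioxy-5β,10β-methanodecalin-4α-ol F7. Dessâ€“Martin oxidation of F7 comes back to the route at 9.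

Step 9. Sulfonylation may occur on the wrong enol tautomer of the ambident diosphenol, or the coupling in step 10 may be outrun by S–O cleavage of the hindered triflate; either would misplace or lose the C4 substituent. The fallback sets out from 14. Excess MeMgBr with CeCl3 (THF, −78 → 0 °C) should add to C4 from the equatorial α face to give 8,8-ethylenedioxy-4α,10β-dimethyl-5α-decalin-3,4β-diol F8. Parikh–Doering oxidation (SO3·pyridine, DMSO, Et3N) of the secondary hydroxyl gives 8,8-ethylenedioxy-4β-hydroxy-4α,10β-dimethyl-5α-decalin-3-one F9. SOCl2 in pyridine then removes the axial 4β-hydroxyl together with the anti-periplanar 5α-hydrogen and comes back to the route at 20.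

Step 20. Hydrogen abstraction may occur from the axial C3α–H or from C6 instead of C15, which would misplace the hydroperoxide or the alkene. The fallback sets out from 42. Epoxidation on the α face (mCPBA, NaHCO3, CH2Cl2, 0 °C) gives methyl 8β-acetoxy-4α,5α-epoxy-3β-isobutyryloxy-eudesm-11(13)-en-12-oate F10. Isomerisation with the hindered amide Et2Al(tmp) (diethylaluminium 2,2,6,6-tetramethylpiperidide, toluene, 0 °C), which removes the most accessible methyl proton, gives methyl 8β-acetoxy-5α-hydroxy-3β-isobutyryloxy-eudesma-4(15),11(13)-dien-12-oate F11. Acid-catalysed perhydrolysis of this tertiary allylic alcohol (concentrated H2O2, cat. H2SO4, Et2O, 0 °C), with capture of the allyl cation at C5 from the α face, comes back to the route at 44.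

Further compounds
F1 | step 4 | (R)-6-methoxy-1,2,3,4-tetrahydronaphthalen-1-ol | O[C@@H]1CCCc2cc(OC)ccc12
F2 | step 4 | (R)-6-methoxy-1,2,3,4,5,8-hexahydronaphthalen-1-ol | O[C@@H]1CCCC2=C1CC=C(OC)C2
F3 | step 4 | (R)-8,8-ethylenedioxy-octal-5(10)-en-4α-ol | O[C@@H]1CCCC2=C1CCC3(C2)OCCO3
F4 | step 4 | 4α-(tert-butyldimethylsilyloxy)-8,8-ethylenedioxy-octal-5(10)-ene | CC(C)(C)[Si](C)(C)O[C@@H]1CCCC2=C1CCC3(C2)OCCO3
F5 | step 4 | 14,14-dibromo-4α-(tert-butyldimethylsilyloxy)-8,8-ethylenedioxy-5β,10β-methanodecalin | CC(C)(C)[Si](C)(C)O[C@@H]1CCC[C@@]23C(Br)(Br)[C@@]12CCC4(C3)OCCO4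
F6 | step 4 | 4α-(tert-butyldimethylsilyloxy)-8,8-ethylenedioxy-5β,10β-methanodecalin | CC(C)(C)[Si](C)(C)O[C@@H]1CCC[C@@]23C[C@@]12CCC4(C3)OCCO4
F7 | step 4 | 8,8-ethylenedioxy-5β,10β-methanodecalin-4α-ol | O[C@@H]1CCC[C@@]23C[C@@]12CCC4(C3)OCCO4
F8 | step 9 | 8,8-ethylenedioxy-4α,10β-dimethyl-5α-decalin-3,4β-diol (C3 epimers) | C[C@]1(O)C(O)CC[C@]2(C)CC3(OCCO3)CC[C@@H]12
F9 | step 9 | 8,8-ethylenedioxy-4β-hydroxy-4α,10β-dimethyl-5α-decalin-3-one | C[C@]1(O)C(=O)CC[C@]2(C)CC3(OCCO3)CC[C@@H]12
F10 | step 20 | methyl 8β-acetoxy-4α,5α-epoxy-3β-isobutyryloxy-eudesm-11(13)-en-12-oate | CC(C)C(=O)O[C@H]1CC[C@]2(C)C[C@@H](OC(C)=O)[C@@H](C(=C)C(=O)OC)C[C@]23O[C@]13C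
F11 | step 20 | methyl 8β-acetoxy-5α-hydroxy-3β-isobutyryloxy-eudesma-4(15),11(13)-dien-12-oate | C=C(C(=O)OC)[C@H]1C[C@@]2(O)C(=C)[C@@H](OC(=O)C(C)C)CC[C@]2(C)C[C@H]1OC(C)=O
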